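**Remark (assumption):** iridoid numbering is used for the core (C1 acetal carbon, O2, C3=C4, C5 and C9 ring-fusion carbons, C6–C8 cyclopentane carbons, C10 the CH2O on C8, C11 the carbon on C4); the key lactol is drawn as its 1β-hydroxy anomer, which is expected to dominate the anomeric equilibrium; SAMP, 2,2,2-trifluoroethyl formate, (S)-3-methylpentanoic acid and (R)-diphenylprolinol trimethylsilyl ether are taken as commercial.

## Retrosynthetic overview

1. Endgame: the target comes from a C11 aldehyde (Luche reduction), reached by C10 coumaroylation, Fukuyama reduction of a C11 thioester (latent CH2OH), acetonide cleavage and C1 acylation of a tricyclic lactol thioester in which O7 and O10 are tied as an acetonide (temporary ring C).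
2. Key disconnection: that lactol comes from an acyclic enal bearing a 1,3-dioxan-5-one plus S-ethyl formylthioacetate in one amine-catalysed cascade: Michael addition (C4–C5), aldol closure of the cyclopentane ring B (C8–C9), hemiacetalisation closing the dihydropyran ring A (O2–C1).
3. Enabling feature: in ring B the tertiary carbinol C8 is β to the acetal carbon C1 through C9 (an aldol retron), and C7–O/C8/C10–O is a dihydroxyacetone unit, so a 1,3-dioxan-5-one serves as aldol acceptor and as stereochemical relay from C7 to C8; C1 and C3 are the ends of a 1,5-dialdehyde that closes ring A.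
4. The enal comes from 2,2-dimethyl-1,3-dioxan-5-one by SAMP-hydrazone allylation (sets C7) and cross-metathesis with crotonaldehyde.
5. Ring order: ring C (purchased, temporary), then ring B, then ring A (B and A both in the key step), then ring C is opened.

Key step: step 6

## Route

Step 1
Reactants: 1 2,2-dimethyl-1,3-dioxan-5-one; 2 SAMP [(S)-1-amino-2-(methoxymethyl)pyrrolidine]
Product: 3 SAMP hydrazone of 1
Conditions: cyclohexane, reflux, Dean–Stark trap
Reagents that add atoms: none
Why: Hydrazone condensation driven by azeotropic removal of water installs the auxiliary for the Enders SAMP-hydrazone method; no stereocenter is formed.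

Step 2
Reactants: 3 SAMP hydrazone of 1; 4 allyl bromide
Product: 5 (S,S)-α-allylated SAMP hydrazone
Conditions: t-BuLi, THF, −78 °C; then 4, −100 °C → rt
Reagents that add atoms: none
Why: Enders SAMP-hydrazone α-alkylation: the lithium azaenolate, rigidified by methoxy–lithium chelation, is allylated on its open face, which should set the (S) configuration of the future C7.

Step 3
Reactants: 5 (S,S)-α-allylated SAMP hydrazone
Product: 6 (4S)-4-allyl-2,2-dimethyl-1,3-dioxan-5-one
Conditions: sat. aq. (CO2H)2, Et2O, rt
Reagents that add atoms: water, O
Why: Mild biphasic oxalic acid hydrolysis of the hydrazone should free the ketone without epimerising the α-stereocenter or opening the acetonide, and returns the auxiliary as its oxalate.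

Step 4
Reactants: 6 (4S)-4-allyl-2,2-dimethyl-1,3-dioxan-5-one; 7 (E)-crotonaldehyde
Product: 8 (2E)-4-[(4S)-2,2-dimethyl-5-oxo-1,3-dioxan-4-yl]but-2-enal
Conditions: 7 (5 equiv), second-generation Hoveyda–Grubbs catalyst [RuCl2(H2IMes)(=CH-C6H4-2-O-i-Pr)] (5 mol%), CH2Cl2, 40 °C
Reagents that add atoms: none
Why: Olefin cross-metathesis of a terminal alkene with an excess of the electron-poor partner crotonaldehyde should give the (E)-enal under neutral conditions that leave the ketone α-stereocenter untouched.

Step 5
Reactants: 9 S-ethyl thioacetate; 10 2,2,2-trifluoroethyl formate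
Product: 11 S-ethyl 3-oxopropanethioate (formylthioacetate; largely enol; used at once)
Conditions: LiN(SiMe3)2 (2.1 equiv), THF, −78 °C; then 10; then cold 1 M HCl
Reagents that add atoms: none
Why: Crossed Claisen condensation: the lithium thioester enolate is C-formylated by the activated formate, and the second equivalent of base stores the product as its enolate until the acidic quench.

Step 6
Reactants: 8 (2E)-4-[(4S)-2,2-dimethyl-5-oxo-1,3-dioxan-4-yl]but-2-enal; 11 S-ethyl 3-oxopropanethioate
Product: 14 tricyclic lactol thioester (rings A–B–C; 1R,5S,7S,8R,9S), via Michael adduct 12 (not isolated), via ring-B hydroxy aldehyde 13 (not isolated)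
Conditions: (R)-2-[diphenyl(trimethylsilyloxy)methyl]pyrrolidine (20 mol%), PhCO2H (20 mol%), CH2Cl2, 0 °C → rt
Reagents that add atoms: none
Why: Proposed new method: the amine converts the enal of 8 into an iminium ion, the enol of 11 adds to C5 (C4–C5 bond), the resulting C1=C9 enamine attacks the C8 ketone of the dioxanone (C8–C9 bond), and after hydrolysis the enol oxygen of the 1,3-dicarbonyl unit adds to the freed C1 aldehyde. The closest known reactions are the diarylprolinol silyl ether-catalysed Michael addition/hemiacetalisation of 1,3-dicarbonyl compounds with enals and iminium–enamine Michael/intramolecular aldol cascades, merged here on an enal that carries its own ketone acceptor. Ring B closes by a 5-(enolexo)-exo-trig aldol and ring A by a 6-exo-trig hemiacetalisation. C5 is set by the (R)-catalyst, whose diphenyl(silyloxy)methyl group shields one face of the (E)-iminium ion, and C8 by the substrate, because the three-atom tether C6–C5–C9 reaches the carbonyl only on the face syn to C6, so ring B is cis-fused to ring C and the C8 hydroxyl ends up trans to the C7 oxygen. C9 should follow from a hydrogen-bonded aldol transition state with iminium and alkoxide syn, and, being epimerisable through the enamine, is corrected thermodynamically because only the isomer with C1 cis to C4 can close the cis-fused lactol, whose C1 hydroxyl then settles in the β (axial, anti to C8) position. The step needs the amine to activate only the aldehyde (first as acceptor, then as donor) while the ketone acts only as electrophile, which the bulky catalyst should secure because it does not form enamines with the α-branched dioxanone, and a competing aldol from C4 is reversible whereas lactol formation removes the 1,3-dicarbonyl as an unreactive vinylogous thiocarbonate.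

Step 7
Reactants: 14 tricyclic lactol thioester; 15 (S)-3-methylpentanoic acid
Product: 16 1β-O-[(S)-3-methylpentanoyl] lactol ester (thioester, acetonide)
Conditions: EDC·HCl, DMAP (cat.), CH2Cl2, 0 °C
Reagents that add atoms: none
Why: Steglich esterification of the hemiacetal hydroxyl, the only acylable OH since the tertiary C8–OH is inert, should trap the equilibrating lactol as the 1β-ester in which the acyloxy group is axial and anti to C8 on the convex face.

Step 8
Reactants: 16 1β-O-acyl thioester acetonide
Product: 17 1β-O-acyl 7,8,10-triol thioester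
Conditions: AcOH/H2O/THF (3:1:1), 40 °C
Reagents that add atoms: none
Why: Acid-catalysed acetal hydrolysis opens the 1,3-dioxane at this stage because the enol ether, deactivated as a vinylogous thioester, and the acyl acetal should tolerate aqueous acetic acid better than the later C11 aldehyde would.

Step 9
Reactants: 17 1β-O-acyl 7,8,10-triol thioester
Product: 18 1β-O-acyl 7,8,10-triol C11 aldehyde
Conditions: Et3SiH, Pd/C (10 wt% palladium on carbon), acetone, rt
Reagents that add atoms: none
Why: Fukuyama reduction: oxidative addition of zerovalent palladium into the C–S bond followed by hydride transfer from the silane should give the aldehyde without touching the ester or the push-pull C3=C4 bond.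

Step 10
Reactants: 19 (E)-p-coumaric acid
Product: 21 (E)-3-[4-(tert-butyldimethylsilyloxy)phenyl]prop-2-enoic acid, via bis-silylated coumarate 20 (not isolated)
Conditions: TBSCl (2.2 equiv), imidazole, DMF, rt; then AcOH/THF/H2O, rt
Reagents that add atoms: tert-butyldimethylsilyl chloride, CC(C)(C)[Si](C)(C)Cl
Why: Silylation of both acidic OH groups followed by selective hydrolysis of the far more labile silyl ester leaves the phenol protected and the acid free.

Step 11
Reactants: 18 1β-O-acyl 7,8,10-triol C11 aldehyde; 21 (E)-3-[4-(tert-butyldimethylsilyloxy)phenyl]prop-2-enoic acid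
Product: 22 10-O-(4-O-TBS-p-coumaroyl) C11 aldehyde
Conditions: EDC·HCl, DMAP (cat.), CH2Cl2, −20 → 0 °C
Reagents that add atoms: none
Why: Carbodiimide (Steglich) esterification with about one equivalent of acid at low temperature should select the primary C10–OH over the secondary C7–OH and the tertiary C8–OH.

Step 12
Reactants: 22 10-O-(4-O-TBS-p-coumaroyl) C11 aldehyde
Product: 23 10-O-(p-coumaroyl) C11 aldehyde
Conditions: Bu4NF/AcOH (1:1), THF, 0 °C
Reagents that add atoms: none
Why: Acetic acid-buffered fluoride desilylation cleaves the aryl silyl ether, the most labile Si–O bond, under near-neutral conditions that should avoid acyl migration or loss of the anomeric ester while C4 still carries the stabilising formyl group.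

Step 13
Reactants: 23 10-O-(p-coumaroyl) C11 aldehyde
Product: 24 target CNP0241834.1
Conditions: NaBH4, CeCl3·7H2O, MeOH/THF, −78 °C
Reagents that add atoms: none
Why: Luche reduction should give clean 1,2-reduction of the vinylogous formyl group to the C11 allylic alcohol while the acyl acetal, the cinnamate and the phenol remain untouched at low temperature.

## Compound list

1 | 2,2-dimethyl-1,3-dioxan-5-one | CC1(C)OCC(=O)CO1 | starting material
2 | SAMP, (S)-1-amino-2-(methoxymethyl)pyrrolidine | COC[C@@H]1CCCN1N | starting material
3 | (S)-N-(2,2-dimethyl-1,3-dioxan-5-ylidene)-2-(methoxymethyl)pyrrolidin-1-amine | COC[C@@H]1CCCN1N=C1COC(C)(C)OC1 | intermediate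
4 | allyl bromide | C=CCBr | starting material
5 | (2S)-N-[(4S)-4-allyl-2,2-dimethyl-1,3-dioxan-5-ylidene]-2-(methoxymethyl)pyrrolidin-1-amine (drawn as the kinetically expected Z hydrazone; C=N geometry of no consequence) | COC[C@@H]1CCCN1/N=C1/COC(C)(C)O[C@H]1CC=C | intermediate
6 | (4S)-4-allyl-2,2-dimethyl-1,3-dioxan-5-one | C=CC[C@@H]1OC(C)(C)OCC1=O | intermediate
7 | (E)-crotonaldehyde | C/C=C/C=O | starting material
8 | (2E)-4-[(4S)-2,2-dimethyl-5-oxo-1,3-dioxan-4-yl]but-2-enal | O=C/C=C/C[C@@H]1OC(C)(C)OCC1=O | intermediate
9 | S-ethyl thioacetate | CCSC(C)=O | starting material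
10 | 2,2,2-trifluoroethyl formate | O=COCC(F)(F)F | starting material
11 | S-ethyl 3-oxopropanethioate (aldehyde form drawn; largely enol) | CCSC(=O)CC=O | intermediate
12 | Michael adduct, S-ethyl (3S)-3-{[(4S)-2,2-dimethyl-5-oxo-1,3-dioxan-4-yl]methyl}-2-(hydroxymethylidene)-5-oxopentanethioate (enol form; catalyst-bound as enamine in the flask) | CCSC(=O)C(=CO)[C@H](CC=O)C[C@@H]1OC(C)(C)OCC1=O | intermediate (not isolated)
13 | ring-B hydroxy aldehyde: cis-fused cyclopentane–dioxane with C8–OH, C9–CHO and the C5 enolised formylthioacetate side chain (open form of 14) | OC=C(C(=O)SCC)[C@H]1C[C@@H]2OC(C)(C)OC[C@]2(O)[C@H]1C=O | intermediate (not isolated)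
14 | tricyclic lactol thioester: S-ethyl (1R,5S,7S,8R,9S)-1,8-dihydroxy-7,10-O-isopropylidene-iridoid-3-ene-11-thioate | O[C@@H]1OC=C(C(=O)SCC)[C@H]2C[C@@H]3OC(C)(C)OC[C@]3(O)[C@@H]12 | intermediate
15 | (S)-3-methylpentanoic acid | CC[C@H](C)CC(=O)O | starting material
16 | (1S,5S,7S,8R,9S) 1-O-[(S)-3-methylpentanoyl] derivative of 14 | CC[C@H](C)CC(=O)O[C@@H]1OC=C(C(=O)SCC)[C@H]2C[C@@H]3OC(C)(C)OC[C@]3(O)[C@@H]12 | intermediate
17 | (1S,5S,7S,8R,9S) 1-O-acyl 7,8,10-triol S-ethyl thioester | CC[C@H](C)CC(=O)O[C@@H]1OC=C(C(=O)SCC)[C@H]2C[C@H](O)[C@](O)(CO)[C@@H]12 | intermediate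
18 | (1S,5S,7S,8R,9S) 1-O-acyl 7,8,10-triol C11 aldehyde | CC[C@H](C)CC(=O)O[C@@H]1OC=C(C=O)[C@H]2C[C@H](O)[C@](O)(CO)[C@@H]12 | intermediate
19 | (E)-p-coumaric acid | OC(=O)/C=C/c1ccc(O)cc1 | starting material
20 | tert-butyldimethylsilyl (E)-3-[4-(tert-butyldimethylsilyloxy)phenyl]prop-2-enoate | CC(C)(C)[Si](C)(C)OC(=O)/C=C/c1ccc(O[Si](C)(C)C(C)(C)C)cc1 | intermediate (not isolated)
21 | (E)-3-[4-(tert-butyldimethylsilyloxy)phenyl]prop-2-enoic acid | OC(=O)/C=C/c1ccc(O[Si](C)(C)C(C)(C)C)cc1 | intermediate
22 | 10-O-[(E)-4-(tert-butyldimethylsilyloxy)cinnamoyl] derivative of 18 | CC[C@H](C)CC(=O)O[C@@H]1OC=C(C=O)[C@H]2C[C@H](O)[C@](O)(COC(=O)/C=C/c3ccc(O[Si](C)(C)C(C)(C)C)cc3)[C@@H]12 | intermediate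
23 | 10-O-(E)-p-coumaroyl C11 aldehyde | CC[C@H](C)CC(=O)O[C@@H]1OC=C(C=O)[C@H]2C[C@H](O)[C@](O)(COC(=O)/C=C/c3ccc(O)cc3)[C@@H]12 | intermediate
24 | CNP0241834.1 | CC[C@H](C)CC(=O)O[C@@H]1OC=C(CO)[C@H]2C[C@H](O)[C@](O)(COC(=O)/C=C/c3ccc(O)cc3)[C@@H]12 | target

## Step count and risks

Total steps: 13. Longest linear sequence: 11 steps (1–4, 6–9, 11–13).

**Step 6 (key cascade).** Possible failure processes:
- amine condensation at the dioxanone ketone and intramolecular Michael addition of that enamine onto the enal;
- γ-deprotonation of the iminium ion to a dienamine with loss of the δ-alkoxy group;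
- partial epimerisation at C7 before ring closure;
- an aldol closure that is slow under the hindered catalyst, or that does not funnel into the cis-fused lactol.

Fallback (known chemistry, two stages): starting from 8 and 11, the established diarylprolinol silyl ether Michael addition/hemiacetalisation of a 1,3-dicarbonyl compound with an enal is run cold (−20 °C, wet toluene, short time) and stopped at the monocyclic 2-hydroxy-3,4-dihydro-2H-pyran, monocyclic lactol F1. F1 is isolated and ring B is then closed separately by an amine-catalysed intramolecular aldol of the lactol/aldehyde onto the ketone (pyrrolidine/AcOH 20 mol% in CH2Cl2, or L-proline in DMSO). Enamine activation again makes the aldehyde the donor, and the cis-fused lactol is the thermodynamic sink. The sequence returns to the route at 14.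

**Step 11 (regioselective coumaroylation).** Possible failure processes: competing acylation of the secondary C7 hydroxyl, double acylation, or acyl migration between O10 and O7.
Fallback: starting from 18, acid 21 is converted into (E)-3-[4-(tert-butyldimethylsilyloxy)phenyl]prop-2-enoyl chloride F2 ((COCl)2, cat. DMF, CH2Cl2). Triol 18 is then acylated under dimethyltin dichloride catalysis (Me2SnCl2 5 mol%, K2CO3, THF, rt), in which a transient cyclic stannylene across the C8/C10 diol activates only the primary oxygen. The sequence returns at 22.

**Step 9 (Fukuyama reduction).** Possible failure processes: slow oxidative addition into the electron-rich vinylogous thioester, palladium-catalysed silylation of the free hydroxyls by the silane, or catalyst poisoning by sulfur.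
Fallback: starting from 14, the thioester is reduced with a hydride instead (i-Bu2AlH, 3.3 equiv, CH2Cl2, −78 °C; thioester to aldehyde while the lactol is held as its aluminium alkoxide) to give formyl lactol F3. Steglich esterification of F3 with 15 (EDC·HCl, DMAP) gives 1-O-acyl formyl acetonide F4. The acetonide is then cleaved under near-neutral conditions (CeCl3·7H2O, cat. oxalic acid, MeCN, rt), chosen because the 4-formyl enol ether is less acid-tolerant than the thioester. The sequence returns at 18.

## Further compounds

F1 | step 6 | S-ethyl (4S)-4-{[(4S)-2,2-dimethyl-5-oxo-1,3-dioxan-4-yl]methyl}-2-hydroxy-3,4-dihydro-2H-pyran-5-carbothioate (anomeric mixture at the lactol carbon) | CCSC(=O)C1=COC(O)C[C@@H]1C[C@@H]2OC(C)(C)OCC2=O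
F2 | step 11 | (E)-3-[4-(tert-butyldimethylsilyloxy)phenyl]prop-2-enoyl chloride | ClC(=O)/C=C/c1ccc(O[Si](C)(C)C(C)(C)C)cc1
F3 | step 9 | (1R,5S,7S,8R,9S)-1,8-dihydroxy-7,10-O-isopropylidene-iridoid-3-en-11-al (formyl lactol) | O[C@@H]1OC=C(C=O)[C@H]2C[C@@H]3OC(C)(C)OC[C@]3(O)[C@@H]12
F4 | step 9 | (1S,5S,7S,8R,9S) 1-O-[(S)-3-methylpentanoyl] derivative of F3 | CC[C@H](C)CC(=O)O[C@@H]1OC=C(C=O)[C@H]2C[C@@H]3OC(C)(C)OC[C@]3(O)[C@@H]12
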